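**Plan**

- Retrosynthesis: the 5-O-methyl/7-OH pattern is adjusted last, through a 7-O-benzyl ether, from the 5,7-dihydroxy-6,8,4'-trimethoxyflavone; the pyranone O1–C2 bond is then cut to an o-hydroxyaryl 1,3-diketone.
- Ring A is cut at C6–C7 and C4a–C8a. C7, C8 and C8a carry O, OMe and O, which is the pattern of dimethyl methoxymalonate; C4a, C5 and C6 are the CH2–CO–CH2OMe end of an open-chain 1,3,5-triketone that already holds C2–C4 and ring B.
- Forward: the chain is joined first (C4a–C5, dianion acylation), then ring A is closed by a double Claisen condensation, then ring C by cyclodehydration, then benzylation, methylation and hydrogenolysis.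
- The ring A triol has a mirror plane through C4a and C7, so either ortho hydroxyl closes ring C to the same flavone.
- The target has no stereocentre, so nothing has to be controlled.

Key step: step 2

Assumption: LiN(iPr)2 is used as the purchased solution, the enolate salts 3, 6 and 7 are drawn as separated ions with unspecified double-bond geometry, and the malonate is charged as its preformed lithium enolate because its acidic C–H would otherwise protonate the trianion.

**Step 1**
Reactants: 1 1-(4-methoxyphenyl)butane-1,3-dione; 2 methyl 2-methoxyacetate
Product: 4 1-methoxy-6-(4-methoxyphenyl)hexane-2,4,6-trione, via dilithium dienolate 3 (not isolated)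
Conditions: 1 (2.0 equiv), LiN(iPr)2 (4.2 equiv), THF, 0 °C; then 2 (1.0 equiv), 0 °C to rt; 1 M HCl
Reagents that add atoms: none
Why: Terminal acylation of a β-diketone dianion (Hauser–Harris Claisen condensation) should work because the second deprotonation can only occur at the methyl group, the resulting carbanion is the most nucleophilic site and attacks the activated methoxyacetate carbonyl, and the second equivalent of 3 absorbs the acidic proton of the new triketone so that acylation stops after one event.

**Step 2**
Reactants: 4 1-methoxy-6-(4-methoxyphenyl)hexane-2,4,6-trione; 5 dimethyl 2-methoxymalonate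
Product: 9 1-(2,4,6-trihydroxy-3,5-dimethoxyphenyl)-3-(4-methoxyphenyl)propane-1,3-dione, via trilithium trienolate 6 (not isolated), via lithium malonate enolate 7 (not isolated), via open-chain tetraketo ester 8 (not isolated)
Conditions: 4, LiN(iPr)2 (3.1 equiv), THF, −78 to 0 °C, argon; then 7 (1.3 equiv, from 5 and LiN(iPr)2, THF, −78 °C), 0 °C to rt; then Mg(OMe)2, MeOH, rt to 40 °C; 1 M HCl
Reagents that add atoms: none
Why: Proposed new method: the terminal α-methoxy carbanion of trienolate 6, the least delocalised and hence most nucleophilic of its three carbanion centres, should add to an ester carbonyl of 7 and expel methoxide to forge C6–C7, giving 8 as its polyenolate, and on switching to Mg(OMe)2 in MeOH the C4a carbon between the two chain ketones attacks the remaining ester and expels a second methoxide to forge C4a–C8a. The closest known reaction types are the terminal C-acylation of β-diketone and β-triketone polyanions by esters, including enolate salts of β-keto esters, and the Mg(OMe)2-mediated Claisen cyclisation of 3,5,7-triketo esters to acylphloroglucinols; neither has been run with a malonate as a double acyl donor. Ring A closes by a 6-exo-trig Dieckmann-type acyl substitution, and enolisation of the resulting cyclohexane-1,3,5-trione to the benzenetriol makes the closure irreversible. No stereocentre is created, and the two labile methoxy-bearing sp3 carbons of 8 become the aromatic carbons C6 and C8. The step needs acylation at the chain terminus without proton transfer, and Claisen instead of aldol or lactone folding: the aryl ketone leaves a single terminal carbanion, 5 is delivered as its preformed enolate 7 so that its acidic C–H cannot quench 6, and the ketone that an aldol closure from the aryl-side methylene would have to attack is flanked by two methoxy carbons and tied up as a magnesium enolate chelate. Aldol closures through the methoxy-bearing carbons create a quaternary ring carbon that cannot aromatise and so revert, as does 2-pyranone formation under methoxide, which leaves the aromatic magnesium phenoxide of 9 as the only sink.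

**Step 3**
Reactants: 9 1-(2,4,6-trihydroxy-3,5-dimethoxyphenyl)-3-(4-methoxyphenyl)propane-1,3-dione
Product: 10 5,7-dihydroxy-6,8-dimethoxy-2-(4-methoxyphenyl)-4H-chromen-4-one
Conditions: crude 9, H2SO4 (cat.), AcOH, 90 °C
Reagents that add atoms: none
Why: Acid-catalysed cyclodehydration of an o-hydroxyaryl 1,3-diketone (the closing step of the Baker–Venkataraman flavone synthesis) should close ring C by addition of an ortho phenol to the enolised aryl ketone and loss of water, and the mirror symmetry of 9 means both ortho hydroxyls give the same chromone.

**Step 4**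
Reactants: 10 5,7-dihydroxy-6,8-dimethoxy-2-(4-methoxyphenyl)-4H-chromen-4-one
Product: 11 7-(benzyloxy)-5-hydroxy-6,8-dimethoxy-2-(4-methoxyphenyl)-4H-chromen-4-one
Conditions: BnBr (1.05 equiv), K2CO3 (1.1 equiv), acetone, reflux
Reagents that add atoms: benzyl bromide, BrCc1ccccc1
Why: Williamson etherification under weak base should be selective for the 7-hydroxyl, the more acidic phenol para to the pyranone carbonyl, because the 5-hydroxyl is locked in a hydrogen bond to the C4 carbonyl and stays unreactive towards one equivalent of benzyl bromide.

**Step 5**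
Reactants: 11 7-(benzyloxy)-5-hydroxy-6,8-dimethoxy-2-(4-methoxyphenyl)-4H-chromen-4-one
Product: 12 7-(benzyloxy)-5,6,8-trimethoxy-2-(4-methoxyphenyl)-4H-chromen-4-one
Conditions: Me2SO4 (3 equiv), K2CO3 (5 equiv), acetone, reflux
Reagents that add atoms: dimethyl sulfate, COS(=O)(=O)OC
Why: Williamson methylation with excess dimethyl sulfate in refluxing acetone should overcome the chelation of the 5-hydroxyl, as is routine for 5-hydroxy polymethoxyflavones, while the benzyl ether and the chromone are inert to K2CO3.

**Step 6**
Reactants: 12 7-(benzyloxy)-5,6,8-trimethoxy-2-(4-methoxyphenyl)-4H-chromen-4-one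
Product: 13 7-hydroxy-5,6,8-trimethoxy-2-(4-methoxyphenyl)-4H-chromen-4-one (7-hydroxy-4',5,6,8-tetramethoxyflavone)
Conditions: H2 (1 atm), Pd/C (10% Pd on carbon), EtOAc/MeOH, rt
Reagents that add atoms: none
Why: Catalytic hydrogenolysis should cleave only the benzylic C–O bond, since aryl methyl ethers are inert and the conjugated C2=C3 bond of a flavone is not reduced at room temperature and atmospheric pressure.

**Compound list**

1 | 1-(4-methoxyphenyl)butane-1,3-dione | COc1ccc(C(=O)CC(C)=O)cc1 | starting material
2 | methyl 2-methoxyacetate | COCC(=O)OC | starting material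
3 | dilithium 1-(4-methoxyphenyl)buta-1,3-diene-1,3-diolate (dienolate of 1) | [Li+].[Li+].C=C([O-])C=C([O-])c1ccc(OC)cc1 | intermediate
4 | 1-methoxy-6-(4-methoxyphenyl)hexane-2,4,6-trione | COCC(=O)CC(=O)CC(=O)c1ccc(OC)cc1 | intermediate
5 | dimethyl 2-methoxymalonate | COC(C(=O)OC)C(=O)OC | starting material
6 | trilithium 6-methoxy-1-(4-methoxyphenyl)hexa-1,3,5-triene-1,3,5-triolate (trienolate of 4) | [Li+].[Li+].[Li+].COC=C([O-])C=C([O-])C=C([O-])c1ccc(OC)cc1 | intermediate
7 | lithium 1,2,3-trimethoxy-3-oxoprop-1-en-1-olate (enolate of 5) | [Li+].COC(=O)C(OC)=C([O-])OC | intermediate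
8 | methyl 2,4-dimethoxy-9-(4-methoxyphenyl)-3,5,7,9-tetraoxononanoate (formed as its polyenolate, C2 and C4 not defined) | COC(=O)C(OC)C(=O)C(OC)C(=O)CC(=O)CC(=O)c1ccc(OC)cc1 | intermediate
9 | 1-(2,4,6-trihydroxy-3,5-dimethoxyphenyl)-3-(4-methoxyphenyl)propane-1,3-dione | COc1ccc(C(=O)CC(=O)c2c(O)c(OC)c(O)c(OC)c2O)cc1 | intermediate
10 | 5,7-dihydroxy-6,8-dimethoxy-2-(4-methoxyphenyl)-4H-chromen-4-one | COc1ccc(-c2cc(=O)c3c(O)c(OC)c(O)c(OC)c3o2)cc1 | intermediate
11 | 7-(benzyloxy)-5-hydroxy-6,8-dimethoxy-2-(4-methoxyphenyl)-4H-chromen-4-one | COc1ccc(-c2cc(=O)c3c(O)c(OC)c(OCc4ccccc4)c(OC)c3o2)cc1 | intermediate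
12 | 7-(benzyloxy)-5,6,8-trimethoxy-2-(4-methoxyphenyl)-4H-chromen-4-one | COc1ccc(-c2cc(=O)c3c(OC)c(OC)c(OCc4ccccc4)c(OC)c3o2)cc1 | intermediate
13 | 7-hydroxy-5,6,8-trimethoxy-2-(4-methoxyphenyl)-4H-chromen-4-one | COc1ccc(-c2cc(=O)c3c(OC)c(OC)c(O)c(OC)c3o2)cc1 | target

**Step count**

Total steps: 6. Longest linear sequence: 6 steps (from 1 to 13).

**Steps most likely to fail**

Step 2. The enolised malonate may be too poor an acyl donor, or proton exchange may outrun acylation. The tetraketo ester may also fold by aldol attack of the aryl-side methylene to a resorcinol, or fragment by retro-Claisen cleavage under methoxide. The fallback gives up the open-chain construction of ring A and uses only known aromatic chemistry. Purchased acacetin F1 (5,7-dihydroxy-4'-methoxyflavone) is brominated at C6 and C8 with Br2 in AcOH at rt to 6,8-dibromoacacetin F2. This is benzylated at O-7 (BnBr, K2CO3, acetone, reflux) to the 7-O-benzyl ether F3 and methylated at O-5 (Me2SO4, K2CO3, acetone, reflux) to the 5-O-methyl ether F4. Both bromides are then exchanged for methoxide with NaOMe and CuBr in DMF/MeOH at 110 °C (copper-catalysed Ullmann-type methanolysis of aryl bromides). This fallback does not branch from a numbered compound: F1 replaces compounds 1 to 11, and the sequence comes back to the route at compound 12, one step before the target.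

Step 1. Proton exchange between the dianion and the enolisable ester or the product, or a second addition to the product, may erode the Claisen acylation. The fallback makes the same C4a–C5 bond as an aldol addition and corrects the oxidation level afterwards. It sets out from compound 1: its dianion 3 (LiN(iPr)2, THF, −78 °C) adds through the terminal carbon to methoxyacetaldehyde to give racemic 5-hydroxy-6-methoxy-1-(4-methoxyphenyl)hexane-1,3-dione F5. Dess–Martin periodinane in CH2Cl2 at 0 °C oxidises the secondary alcohol, and the sequence comes back to the route at compound 4.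

Step 4. Alkylation at O-7, which is flanked by two methoxy groups, may be too slow to stay ahead of alkylation at O-5, leading to incomplete conversion or mixed ethers. The fallback moves the selectivity from the protection to the deprotection. It sets out from compound 10, which is benzylated at both oxygens (BnBr in excess, K2CO3, DMF, 60 °C) to 5,7-bis(benzyloxy)-6,8-dimethoxy-2-(4-methoxyphenyl)-4H-chromen-4-one F6. MgBr2·OEt2 in toluene/Et2O at 80 °C then removes only the 5-O-benzyl group, through chelation between the C4 carbonyl and O-5, and the sequence comes back to the route at compound 11.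

**Further compounds**

F1 | step 2 | acacetin, 5,7-dihydroxy-2-(4-methoxyphenyl)-4H-chromen-4-one (purchased entry compound) | COc1ccc(-c2cc(=O)c3c(O)cc(O)cc3o2)cc1
F2 | step 2 | 6,8-dibromo-5,7-dihydroxy-2-(4-methoxyphenyl)-4H-chromen-4-one | COc1ccc(-c2cc(=O)c3c(O)c(Br)c(O)c(Br)c3o2)cc1
F3 | step 2 | 7-(benzyloxy)-6,8-dibromo-5-hydroxy-2-(4-methoxyphenyl)-4H-chromen-4-one | COc1ccc(-c2cc(=O)c3c(O)c(Br)c(OCc4ccccc4)c(Br)c3o2)cc1
F4 | step 2 | 7-(benzyloxy)-6,8-dibromo-5-methoxy-2-(4-methoxyphenyl)-4H-chromen-4-one | COc1ccc(-c2cc(=O)c3c(OC)c(Br)c(OCc4ccccc4)c(Br)c3o2)cc1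
F5 | step 1 | rac-5-hydroxy-6-methoxy-1-(4-methoxyphenyl)hexane-1,3-dione | COCC(O)CC(=O)CC(=O)c1ccc(OC)cc1
F6 | step 4 | 5,7-bis(benzyloxy)-6,8-dimethoxy-2-(4-methoxyphenyl)-4H-chromen-4-one | COc1ccc(-c2cc(=O)c3c(OCc4ccccc4)c(OC)c(OCc4ccccc4)c(OC)c3o2)cc1
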